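## Retrosynthetic overview

1. The hydroperoxide is unmasked last from a peroxyketal. The (E,E)-diene comes from a Stille coupling of an (E)-alkenyl iodide on ring A with a peroxyketal-bearing (E)-alkenylstannane.
2. Ring B (the cyclopentenone) is closed late by ring-closing metathesis of a vinyl ketone with a vinyl group. Its cis methyl/ring-A pattern comes from an Ireland–Claisen rearrangement of an (E)-crotyl ester.
3. The tertiary carbinol and CH2OAc come from an exocyclic methylene by face-selective dihydroxylation (isolated as a cis-fused δ-lactone).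
4. The inter-ring C–C bond and the ring A stereocentres come from the new step: a catalytic enantioselective opening of a meso cyclopentene oxide by a ketene silyl acetal.
5. Ring order: ring A is bought (cyclopent-3-en-1-ylmethanol), then the inter-ring bond, then ring B, then the side chain.

Assumption: salen = N,N'-bis(3,5-di-tert-butylsalicylidene)cyclohexane-1,2-diaminate; [(S,S)-salen]CrF (from commercial [(S,S)-salen]CrCl and AgF) is taken to attack the epoxide carbon that becomes the (S) ring carbon of 9, by analogy with azide openings; if the sense is reversed the (R,R) complex is used and nothing else changes.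

## Route

Step 1
Reactants: 1 cyclopent-3-en-1-ylmethanol
Product: 2 cyclopent-3-ene-1-carbaldehyde
Conditions: Dess–Martin periodinane, CH2Cl2, 0 °C → rt
Reagents that add atoms: none
Why: Dess–Martin oxidation stops cleanly at the aldehyde; the substrate has no stereocentre.

Step 2
Reactants: 2 cyclopent-3-ene-1-carbaldehyde
Product: 3 4-ethynylcyclopent-1-ene
Conditions: dimethyl (1-diazo-2-oxopropyl)phosphonate, K2CO3, MeOH, 0 °C → rt
Reagents that add atoms: dimethyl (1-diazo-2-oxopropyl)phosphonate, CC(=O)C(=[N+]=[N-])P(=O)(OC)OC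
Why: Ohira–Bestmann (Seyferth–Gilbert) homologation turns the aldehyde into the terminal alkyne; the α-carbon lies on the mirror plane of the ring, so enolisation costs nothing.

Step 3
Reactants: 3 4-ethynylcyclopent-1-ene
Product: 5 4-[(E)-1-iodoprop-1-en-2-yl]cyclopent-1-ene, via alkenylalane 4 (not isolated)
Conditions: Me3Al, Cp2ZrCl2 (0.25 equiv), CH2Cl2, 0 °C → rt; then I2, THF, −30 → 0 °C
Reagents that add atoms: trimethylaluminium, C[Al](C)C; iodine, II
Why: Negishi zirconocene-catalysed carboalumination adds Me and Al syn across the terminal alkyne with Al on the terminal carbon, and iodinolysis with retention gives the (E)-iodoalkene; the internal ring alkene does not react.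

Step 4
Reactants: 5 4-[(E)-1-iodoprop-1-en-2-yl]cyclopent-1-ene
Product: 6 meso-(1R,5S)-3-[(E)-1-iodoprop-1-en-2-yl]-6-oxabicyclo[3.1.0]hexane (epoxide oxygen trans to the iodoalkenyl group)
Conditions: mCPBA, CH2Cl2, 0 °C; minor cis epoxide removed by chromatography
Reagents that add atoms: 3-chloroperoxybenzoic acid, OOC(=O)c1cccc(Cl)c1
Why: Prilezhaev epoxidation occurs at the electron-rich cyclopentene (the iodoalkene is deactivated) and mainly on the face away from the 4-substituent (about 4:1 expected), which fixes the trans relation between epoxide oxygen and side-chain carbon.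

Step 5
Reactants: 6 meso trans-epoxide; 7 tert-butyl[(1-methoxyethenyl)oxy]dimethylsilane
Product: 9 methyl 2-[(1S,2R,4S)-2-hydroxy-4-[(E)-1-iodoprop-1-en-2-yl]cyclopentyl]acetate, via silyl ether 8 (not isolated)
Conditions: [(S,S)-salen]CrF (5 mol%), 4 Å MS, tBuOMe, 0 °C → rt; then 1 M HCl in MeOH, rt
Reagents that add atoms: none
Why: Proposed new method: fluoride on the trivalent chromium centre takes the silyl group of 7 and leaves an O-bound chromium ester enolate, a second (salen)Cr unit binds the meso epoxide as a Lewis acid, and the enolate carbon opens one of the two enantiotopic C–O bonds from the rear (SN2, inversion) in a two-metal head-to-tail transition state, so the CH2CO2Me group arrives cis to the iodoalkenyl group and trans to oxygen and the catalyst fixes all three ring stereocentres; the chromium alkoxide is silylated by the next molecule of 7, which closes the cycle; closest known reaction type: the (salen)CrN3-catalysed desymmetrising azidolysis of meso epoxides with Me3SiN3 (same two-metal mechanism and silyl turnover) and the racemic Lewis-acid (Mukaiyama-type) opening of epoxides by ketene silyl acetals.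

Step 6
Reactants: 9 methyl 2-[(1S,2R,4S)-2-hydroxy-4-[(E)-1-iodoprop-1-en-2-yl]cyclopentyl]acetate
Product: 10 methyl 2-[(1S,4S)-4-[(E)-1-iodoprop-1-en-2-yl]-2-oxocyclopentyl]acetate
Conditions: Dess–Martin periodinane, CH2Cl2, rt
Reagents that add atoms: none
Why: Dess–Martin oxidation of the secondary alcohol is neutral, so the adjacent α-stereocentre is not epimerised.

Step 7
Reactants: 10 methyl 2-[(1S,4S)-4-[(E)-1-iodoprop-1-en-2-yl]-2-oxocyclopentyl]acetate
Product: 11 methyl 2-[(1S,4S)-4-[(E)-1-iodoprop-1-en-2-yl]-2-methylidenecyclopentyl]acetate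
Conditions: Zn, CH2Br2, TiCl4, THF/CH2Cl2, 0 °C → rt
Reagents that add atoms: dibromomethane, BrCBr
Why: Takai–Lombardo methylenation is non-basic, so the enolisable α-stereocentre is kept and the ester is untouched.

Step 8
Reactants: 11 methyl 2-[(1S,4S)-4-[(E)-1-iodoprop-1-en-2-yl]-2-methylidenecyclopentyl]acetate
Product: 13 (4aS,6S,7aR)-7a-hydroxy-6-[(E)-1-iodoprop-1-en-2-yl]hexahydrocyclopenta[c]pyran-3(1H)-one, via diol ester 12 (not isolated)
Conditions: OsO4 (2 mol%), N-methylmorpholine N-oxide, acetone/H2O, rt; then TsOH (cat.), CH2Cl2, rt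
Reagents that add atoms: N-methylmorpholine N-oxide, C[N+]1([O-])CCOCC1; water, O
Why: Upjohn dihydroxylation: OsO4 adds to the exocyclic alkene from the face opposite the two cis ring substituents, so the new tertiary OH is trans and the CH2OH cis to the acetate arm (this sets the quaternary carbinol centre), and the cis CH2OH then lactonises to the cis-fused δ-lactone.

Step 9
Reactants: 13 (4aS,6S,7aR)-7a-hydroxy-6-[(E)-1-iodoprop-1-en-2-yl]hexahydrocyclopenta[c]pyran-3(1H)-one
Product: 14 methyl 2-[(5R,6S,8S)-8-[(E)-1-iodoprop-1-en-2-yl]-2,2-dimethyl-1,3-dioxaspiro[4.4]nonan-6-yl]acetate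
Conditions: 2,2-dimethoxypropane, MeOH, CSA (cat.), rt
Reagents that add atoms: 2,2-dimethoxypropane, COC(C)(C)OC; methanol, CO
Why: acid-catalysed methanolysis of the lactone is pulled to the open form by trapping the freed 1,2-diol as its acetonide (ketalisation); no stereocentre is involved.

Step 10
Reactants: 14 methyl ester acetonide; 15 (E)-but-2-en-1-ol
Product: 16 (E)-but-2-en-1-yl 2-[(5R,6S,8S)-8-[(E)-1-iodoprop-1-en-2-yl]-2,2-dimethyl-1,3-dioxaspiro[4.4]nonan-6-yl]acetate
Conditions: Ti(OiPr)4 (0.2 equiv), 15 (10 equiv), toluene, 4 Å MS, 90 °C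
Reagents that add atoms: none
Why: titanate-mediated transesterification exchanges the unhindered methyl ester for the crotyl ester under neutral conditions that keep the acetonide and the (E) geometry.

Step 11
Reactants: 16 (E)-crotyl ester
Product: 19 (2S,3R)-2-[(5R,6S,8S)-8-[(E)-1-iodoprop-1-en-2-yl]-2,2-dimethyl-1,3-dioxaspiro[4.4]nonan-6-yl]-3-methylpent-4-enoic acid, via silyl ketene acetal 17 (not isolated), via silyl ester 18 (not isolated)
Conditions: LiN(iPr)2, THF, −78 °C; Me3SiCl, −78 °C → rt, then 50 °C; 1 M HCl work-up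
Reagents that add atoms: chlorotrimethylsilane, C[Si](C)(C)Cl (silyl groups of 17 and 18 only)
Why: Ireland–Claisen rearrangement: kinetic enolisation in THF puts the ring carbon cis to the crotyl oxygen, the chair transition state with the (E)-crotyl unit gives the 2,3-anti acid (the later cis pattern of ring B), and the allyl terminus adds to the enolate face away from the fully substituted spiro carbon (ring C–H eclipsing the C=C, 1,3-allylic strain control), which sets C2 as S and C3 as R.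

Step 12
Reactants: 19 pentenoic acid
Product: 21 (2S,3R)-N-methoxy-N,3-dimethyl-2-[(5R,6S,8S)-8-[(E)-1-iodoprop-1-en-2-yl]-2,2-dimethyl-1,3-dioxaspiro[4.4]nonan-6-yl]pent-4-enamide, via acyl imidazole 20 (not isolated)
Conditions: 1,1'-carbonyldiimidazole, CH2Cl2, rt; then MeNH(OMe)·HCl, rt
Reagents that add atoms: 1,1'-carbonyldiimidazole, O=C(n1ccnc1)n1ccnc1 (imidazolyl group of 20 only); N,O-dimethylhydroxylamine hydrochloride, Cl.CNOC
Why: amide formation through the acyl imidazolide is base-free, so the α-stereocentre is kept.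

Step 13
Reactants: 21 Weinreb amide
Product: 23 (4S,5R)-4-[(5R,6S,8S)-8-[(E)-1-iodoprop-1-en-2-yl]-2,2-dimethyl-1,3-dioxaspiro[4.4]nonan-6-yl]-5-methylhepta-1,6-dien-3-one, via magnesium hemiaminal 22 (not isolated)
Conditions: CH2=CHMgBr (3 equiv), THF, −20 → 0 °C; poured into cold 1 M HCl
Reagents that add atoms: vinylmagnesium bromide, C=C[Mg]Br
Why: Weinreb ketone synthesis: the chelated tetrahedral intermediate prevents over-addition, and the inverse acidic quench protonates the released amine before it can add to the vinyl ketone.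

Step 14
Reactants: 23 dienone
Product: 24 (4R,5S)-5-[(5R,6S,8S)-8-[(E)-1-iodoprop-1-en-2-yl]-2,2-dimethyl-1,3-dioxaspiro[4.4]nonan-6-yl]-4-methylcyclopent-2-en-1-one
Conditions: second-generation Grubbs catalyst RuCl2(=CHPh)(H2IMes)(PCy3) (5 mol%), CH2Cl2, 40 °C
Reagents that add atoms: none
Why: ring-closing metathesis of the vinyl ketone with the terminal vinyl group closes ring B with loss of ethene under neutral conditions, so the cis stereodiad from step 11 is carried over; the trisubstituted iodoalkene is inert.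

Step 15
Reactants: 24 cyclopentenone acetonide
Product: 25 (4R,5S)-5-[(1S,2R,4S)-2-hydroxy-2-(hydroxymethyl)-4-[(E)-1-iodoprop-1-en-2-yl]cyclopentyl]-4-methylcyclopent-2-en-1-one
Conditions: AcOH/H2O (4:1), 40 °C
Reagents that add atoms: none
Why: mild aqueous acid hydrolyses the acetonide (acetal hydrolysis) without enolising the enone α-centre.

Step 16
Reactants: 25 diol
Product: 26 [(1R,2S,4S)-1-hydroxy-4-[(E)-1-iodoprop-1-en-2-yl]-2-[(1S,5R)-5-methyl-2-oxocyclopent-3-en-1-yl]cyclopentyl]methyl acetate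
Conditions: Ac2O, pyridine, CH2Cl2, 0 °C → rt
Reagents that add atoms: acetic anhydride, CC(=O)OC(C)=O
Why: acylation occurs only at the primary alcohol because the tertiary alcohol needs forcing conditions, and pyridine is too weak a base to epimerise the enone.

Step 17
Reactants: 27 2-methylbut-3-yn-2-ol
Product: 28 3-hydroperoxy-3-methylbut-1-yne
Conditions: 50% aq. H2O2, H2SO4 (cat.), 0 °C (kept in solution)
Reagents that add atoms: hydrogen peroxide, OO
Why: acid-catalysed perhydrolysis (SN1 substitution through the tertiary propargylic cation) by the strongly nucleophilic H2O2 gives the tertiary hydroperoxide.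

Step 18
Reactants: 28 3-hydroperoxy-3-methylbut-1-yne
Product: 29 3-[(2-methoxypropan-2-yl)peroxy]-3-methylbut-1-yne
Conditions: 2-methoxypropene, PPTS (cat.), CH2Cl2, 0 °C
Reagents that add atoms: 2-methoxypropene, COC(C)=C
Why: acid-catalysed addition of the O–O–H group to the enol ether gives the monoperoxyketal, a protecting group stable to base, tin hydride and palladium.

Step 19
Reactants: 29 peroxyketal alkyne
Product: 30 tributyl[(E)-3-[(2-methoxypropan-2-yl)peroxy]-3-methylbut-1-en-1-yl]stannane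
Conditions: Bu3SnH, PdCl2(PPh3)2 (2 mol%), THF, 0 °C
Reagents that add atoms: tributyltin hydride, CCCC[SnH](CCCC)CCCC
Why: palladium-catalysed syn hydrostannation puts tin on the unhindered terminal carbon (quaternary propargylic centre) and gives the (E)-alkenylstannane; the dialkyl peroxide is not reduced without a radical initiator.

Step 20
Reactants: 26 iodoalkene acetate; 30 alkenylstannane
Product: 31 [(1R,2S,4S)-1-hydroxy-4-[(2E,4E)-6-[(2-methoxypropan-2-yl)peroxy]-6-methylhepta-2,4-dien-2-yl]-2-[(1S,5R)-5-methyl-2-oxocyclopent-3-en-1-yl]cyclopentyl]methyl acetate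
Conditions: PdCl2(MeCN)2 (5 mol%), DMF, rt, dark
Reagents that add atoms: none
Why: Stille cross-coupling joins the two alkenyl partners with retention at both double bonds to give the (E,E)-diene; neutral phosphine-free conditions leave the peroxyketal, the enone α-centre and the free tertiary alcohol untouched.

Step 21
Reactants: 31 peroxyketal
Product: 32 [(1R,2S,4S)-4-[(2E,4E)-6-hydroperoxy-6-methylhepta-2,4-dien-2-yl]-1-hydroxy-2-[(1S,5R)-5-methyl-2-oxocyclopent-3-en-1-yl]cyclopentyl]methyl acetate (target)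
Conditions: AcOH/THF/H2O (4:2:1), rt
Reagents that add atoms: none
Why: mild acid hydrolysis of the peroxyketal frees the tertiary allylic hydroperoxide; acetate, enone and the cis substituents of ring B are stable under these conditions.

## Compound list

1 | cyclopent-3-en-1-ylmethanol | OCC1CC=CC1 | starting material
2 | cyclopent-3-ene-1-carbaldehyde | O=CC1CC=CC1 | intermediate
3 | 4-ethynylcyclopent-1-ene | C#CC1CC=CC1 | intermediate
4 | [(E)-2-(cyclopent-3-en-1-yl)prop-1-en-1-yl]dimethylalumane | C[Al](C)/C=C(\C)C1CC=CC1 | intermediate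
5 | 4-[(E)-1-iodoprop-1-en-2-yl]cyclopent-1-ene | I/C=C(\C)C1CC=CC1 | intermediate
6 | meso-(1R,5S)-3-[(E)-1-iodoprop-1-en-2-yl]-6-oxabicyclo[3.1.0]hexane, epoxide O trans to the iodoalkenyl group | I/C=C(\C)[C@@H]1C[C@H]2O[C@H]2C1 | intermediate
7 | tert-butyl[(1-methoxyethenyl)oxy]dimethylsilane | COC(=C)O[Si](C)(C)C(C)(C)C | starting material
8 | methyl 2-[(1S,2R,4S)-2-(tert-butyldimethylsilyloxy)-4-[(E)-1-iodoprop-1-en-2-yl]cyclopentyl]acetate | COC(=O)C[C@@H]1C[C@H](/C(C)=C/I)C[C@H]1O[Si](C)(C)C(C)(C)C | intermediate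
9 | methyl 2-[(1S,2R,4S)-2-hydroxy-4-[(E)-1-iodoprop-1-en-2-yl]cyclopentyl]acetate | COC(=O)C[C@@H]1C[C@H](/C(C)=C/I)C[C@H]1O | intermediate
10 | methyl 2-[(1S,4S)-4-[(E)-1-iodoprop-1-en-2-yl]-2-oxocyclopentyl]acetate | COC(=O)C[C@@H]1C[C@H](/C(C)=C/I)CC1=O | intermediate
11 | methyl 2-[(1S,4S)-4-[(E)-1-iodoprop-1-en-2-yl]-2-methylidenecyclopentyl]acetate | COC(=O)C[C@@H]1C[C@H](/C(C)=C/I)CC1=C | intermediate
12 | methyl 2-[(1S,2R,4S)-2-hydroxy-2-(hydroxymethyl)-4-[(E)-1-iodoprop-1-en-2-yl]cyclopentyl]acetate | COC(=O)C[C@@H]1C[C@H](/C(C)=C/I)C[C@]1(O)CO | intermediate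
13 | (4aS,6S,7aR)-7a-hydroxy-6-[(E)-1-iodoprop-1-en-2-yl]hexahydrocyclopenta[c]pyran-3(1H)-one | O=C1C[C@@H]2C[C@H](/C(C)=C/I)C[C@]2(O)CO1 | intermediate
14 | methyl 2-[(5R,6S,8S)-8-[(E)-1-iodoprop-1-en-2-yl]-2,2-dimethyl-1,3-dioxaspiro[4.4]nonan-6-yl]acetate | COC(=O)C[C@@H]1C[C@H](/C(C)=C/I)C[C@]12COC(C)(C)O2 | intermediate
15 | (E)-but-2-en-1-ol | C/C=C/CO | starting material
16 | (E)-but-2-en-1-yl 2-[(5R,6S,8S)-8-[(E)-1-iodoprop-1-en-2-yl]-2,2-dimethyl-1,3-dioxaspiro[4.4]nonan-6-yl]acetate | C/C=C/COC(=O)C[C@@H]1C[C@H](/C(C)=C/I)C[C@]12COC(C)(C)O2 | intermediate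
17 | (E)-O-crotyl O-trimethylsilyl ketene acetal of 16 (ring carbon cis to the crotyloxy group) | C/C=C/CO/C(O[Si](C)(C)C)=C\[C@@H]1C[C@H](/C(C)=C/I)C[C@]12COC(C)(C)O2 | intermediate
18 | trimethylsilyl (2S,3R)-2-[(5R,6S,8S)-8-[(E)-1-iodoprop-1-en-2-yl]-2,2-dimethyl-1,3-dioxaspiro[4.4]nonan-6-yl]-3-methylpent-4-enoate | C[Si](C)(C)OC(=O)[C@@H]([C@H](C)C=C)[C@@H]1C[C@H](/C(C)=C/I)C[C@]12COC(C)(C)O2 | intermediate
19 | (2S,3R)-2-[(5R,6S,8S)-8-[(E)-1-iodoprop-1-en-2-yl]-2,2-dimethyl-1,3-dioxaspiro[4.4]nonan-6-yl]-3-methylpent-4-enoic acid | OC(=O)[C@@H]([C@H](C)C=C)[C@@H]1C[C@H](/C(C)=C/I)C[C@]12COC(C)(C)O2 | intermediate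
20 | (2S,3R)-1-(imidazol-1-yl)-2-[(5R,6S,8S)-8-[(E)-1-iodoprop-1-en-2-yl]-2,2-dimethyl-1,3-dioxaspiro[4.4]nonan-6-yl]-3-methylpent-4-en-1-one | O=C(n1ccnc1)[C@@H]([C@H](C)C=C)[C@@H]1C[C@H](/C(C)=C/I)C[C@]12COC(C)(C)O2 | intermediate
21 | (2S,3R)-N-methoxy-N,3-dimethyl-2-[(5R,6S,8S)-8-[(E)-1-iodoprop-1-en-2-yl]-2,2-dimethyl-1,3-dioxaspiro[4.4]nonan-6-yl]pent-4-enamide | CON(C)C(=O)[C@@H]([C@H](C)C=C)[C@@H]1C[C@H](/C(C)=C/I)C[C@]12COC(C)(C)O2 | intermediate
22 | bromomagnesium alkoxide of the tetrahedral adduct of 21 with vinylmagnesium bromide (carbinol centre undefined) | CON(C)C(O[Mg]Br)(C=C)[C@@H]([C@H](C)C=C)[C@@H]1C[C@H](/C(C)=C/I)C[C@]12COC(C)(C)O2 | intermediate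
23 | (4S,5R)-4-[(5R,6S,8S)-8-[(E)-1-iodoprop-1-en-2-yl]-2,2-dimethyl-1,3-dioxaspiro[4.4]nonan-6-yl]-5-methylhepta-1,6-dien-3-one | C=CC(=O)[C@@H]([C@H](C)C=C)[C@@H]1C[C@H](/C(C)=C/I)C[C@]12COC(C)(C)O2 | intermediate
24 | (4R,5S)-5-[(5R,6S,8S)-8-[(E)-1-iodoprop-1-en-2-yl]-2,2-dimethyl-1,3-dioxaspiro[4.4]nonan-6-yl]-4-methylcyclopent-2-en-1-one | CC1(C)OC[C@@]2(O1)C[C@@H](/C(C)=C/I)C[C@H]2[C@H]3C(=O)C=C[C@H]3C | intermediate
25 | (4R,5S)-5-[(1S,2R,4S)-2-hydroxy-2-(hydroxymethyl)-4-[(E)-1-iodoprop-1-en-2-yl]cyclopentyl]-4-methylcyclopent-2-en-1-one | OC[C@@]1(O)C[C@@H](/C(C)=C/I)C[C@H]1[C@H]1C(=O)C=C[C@H]1C | intermediate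
26 | [(1R,2S,4S)-1-hydroxy-4-[(E)-1-iodoprop-1-en-2-yl]-2-[(1S,5R)-5-methyl-2-oxocyclopent-3-en-1-yl]cyclopentyl]methyl acetate | CC(=O)OC[C@@]1(O)C[C@@H](/C(C)=C/I)C[C@H]1[C@H]1C(=O)C=C[C@H]1C | intermediate
27 | 2-methylbut-3-yn-2-ol | CC(C)(O)C#C | starting material
28 | 3-hydroperoxy-3-methylbut-1-yne | CC(C)(OO)C#C | intermediate
29 | 3-[(2-methoxypropan-2-yl)peroxy]-3-methylbut-1-yne | COC(C)(C)OOC(C)(C)C#C | intermediate
30 | tributyl[(E)-3-[(2-methoxypropan-2-yl)peroxy]-3-methylbut-1-en-1-yl]stannane | CCCC[Sn](CCCC)(CCCC)/C=C/C(C)(C)OOC(C)(C)OC | intermediate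
31 | [(1R,2S,4S)-1-hydroxy-4-[(2E,4E)-6-[(2-methoxypropan-2-yl)peroxy]-6-methylhepta-2,4-dien-2-yl]-2-[(1S,5R)-5-methyl-2-oxocyclopent-3-en-1-yl]cyclopentyl]methyl acetate | CC(=O)OC[C@@]1(O)C[C@@H](/C(C)=C/C=C/C(C)(C)OOC(C)(C)OC)C[C@H]1[C@H]1C(=O)C=C[C@H]1C | intermediate
32 | [(1R,2S,4S)-4-[(2E,4E)-6-hydroperoxy-6-methylhepta-2,4-dien-2-yl]-1-hydroxy-2-[(1S,5R)-5-methyl-2-oxocyclopent-3-en-1-yl]cyclopentyl]methyl acetate | CC(=O)OC[C@@]1(O)C[C@@H](/C(C)=C/C=C/C(C)(C)OO)C[C@H]1[C@H]1C(=O)C=C[C@H]1C | target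

## Step count and risks

Total steps: 21. Longest linear sequence: 18 (steps 1–16, 20, 21); the stannane 30 takes 3 steps (17–19).

The three steps most likely to fail:

**Step 5 (the proposed new desymmetrisation).** The chromium enolate may be too weak a carbon nucleophile, or the enantioselectivity may be low. The fallback uses known chemistry and sets out from 6. The epoxide is opened with the aluminium enolate of methyl acetate (LiN(iPr)2, MeOAc, THF, −78 °C; then Et2AlCl). This gives the racemic trans hydroxy ester, that is 9 together with its mirror image methyl 2-[(1R,2S,4R)-2-hydroxy-4-[(E)-1-iodoprop-1-en-2-yl]cyclopentyl]acetate F1. A lipase-catalysed kinetic resolution (Amano lipase PS, vinyl acetate, tBuOMe) acylates the (R)-carbinol enantiomer to methyl 2-[(1S,2R,4S)-2-acetoxy-4-[(E)-1-iodoprop-1-en-2-yl]cyclopentyl]acetate F2, and the unreacted alcohol F1 is removed by chromatography. K2CO3 in MeOH then cleaves the acetate, and the route is rejoined at 9 (at most half of the material).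

**Step 11 (Ireland–Claisen).** The face selectivity at the enolate carbon rests on acyclic 1,2-induction and could be modest. The fallback sets out from lactone 13 and moves the C–C bond formation onto the rigid bicycle. The tertiary alcohol is silylated (Me3SiOTf, 2,6-lutidine) to (4aS,6S,7aR)-6-[(E)-1-iodoprop-1-en-2-yl]-7a-(trimethylsilyloxy)hexahydrocyclopenta[c]pyran-3(1H)-one F3. Its lithium enolate (LiN(SiMe3)2) undergoes an iridium-catalysed branched-selective allylic alkylation ([Ir(cod)Cl]2, chiral phosphoramidite ligand, (E)-but-2-enyl methyl carbonate). The electrophile enters on the convex face, anti to the ring-fusion C–C bond, and the ligand sets the methyl-bearing centre, giving (4S,4aS,6S,7aR)-4-[(2R)-but-3-en-2-yl]-6-[(E)-1-iodoprop-1-en-2-yl]-7a-(trimethylsilyloxy)hexahydrocyclopenta[c]pyran-3(1H)-one F4. Aminolysis with AlMe3 and MeNH(OMe)·HCl opens the lactone and loses the silyl group on work-up, giving (2S,3R)-2-[(1S,2R,4S)-2-hydroxy-2-(hydroxymethyl)-4-[(E)-1-iodoprop-1-en-2-yl]cyclopentyl]-N-methoxy-N,3-dimethylpent-4-enamide F5. 2,2-Dimethoxypropane with PPTS then gives 21, where the route is rejoined.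

**Step 20 (Stille coupling with the peroxide-bearing stannane).** The O–O bond may not survive palladium, or the stannane 30 may not be obtainable cleanly in step 19. The fallback sets out from 26 and forms the C–OOH bond last instead. A Stille coupling with tributyl(3-methylbut-2-en-1-yl)stannane (PdCl2(MeCN)2, DMF) gives the skipped diene [(1R,2S,4S)-1-hydroxy-4-[(2E)-6-methylhepta-2,5-dien-2-yl]-2-[(1S,5R)-5-methyl-2-oxocyclopent-3-en-1-yl]cyclopentyl]methyl acetate F6. A Schenck ene reaction with singlet oxygen (O2, tetraphenylporphyrin, hν, CH2Cl2, 0 °C) abstracts the doubly allylic hydrogen of the prenyl unit and gives the conjugated tertiary hydroperoxide. Regioisomeric hydroperoxides are removed by HPLC, and the route comes back directly at 32.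

## Further compounds

F1 | step 5 | methyl 2-[(1R,2S,4R)-2-hydroxy-4-[(E)-1-iodoprop-1-en-2-yl]cyclopentyl]acetate | COC(=O)C[C@H]1C[C@@H](/C(C)=C/I)C[C@@H]1O
F2 | step 5 | methyl 2-[(1S,2R,4S)-2-acetoxy-4-[(E)-1-iodoprop-1-en-2-yl]cyclopentyl]acetate | COC(=O)C[C@@H]1C[C@H](/C(C)=C/I)C[C@H]1OC(C)=O
F3 | step 11 | (4aS,6S,7aR)-6-[(E)-1-iodoprop-1-en-2-yl]-7a-(trimethylsilyloxy)hexahydrocyclopenta[c]pyran-3(1H)-one | O=C1C[C@@H]2C[C@H](/C(C)=C/I)C[C@]2(O[Si](C)(C)C)CO1
F4 | step 11 | (4S,4aS,6S,7aR)-4-[(2R)-but-3-en-2-yl]-6-[(E)-1-iodoprop-1-en-2-yl]-7a-(trimethylsilyloxy)hexahydrocyclopenta[c]pyran-3(1H)-one | O=C1[C@@H]([C@H](C)C=C)[C@@H]2C[C@H](/C(C)=C/I)C[C@]2(O[Si](C)(C)C)CO1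
F5 | step 11 | (2S,3R)-2-[(1S,2R,4S)-2-hydroxy-2-(hydroxymethyl)-4-[(E)-1-iodoprop-1-en-2-yl]cyclopentyl]-N-methoxy-N,3-dimethylpent-4-enamide | CON(C)C(=O)[C@@H]([C@H](C)C=C)[C@@H]1C[C@H](/C(C)=C/I)C[C@]1(O)CO
F6 | step 20 | [(1R,2S,4S)-1-hydroxy-4-[(2E)-6-methylhepta-2,5-dien-2-yl]-2-[(1S,5R)-5-methyl-2-oxocyclopent-3-en-1-yl]cyclopentyl]methyl acetate | CC(=O)OC[C@@]1(O)C[C@@H](/C(C)=C/CC=C(C)C)C[C@H]1[C@H]1C(=O)C=C[C@H]1C
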